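**Retrosynthetic overview**
- The strategy rests on C5–C8: (S)-carbinol at C5, (6R,7R)-trans-oxirane, (S)-carbinol at C8, with CH2 groups at C4 and C9. This segment is locally C2-symmetric and maps onto a tartrate-derived trans-epoxide extended identically at both ends.
- Key disconnection: C4–C5 and C8–C9 together, by two-directional asymmetric allylboration of (2S,3S)-oxirane-2,3-dicarbaldehyde, which is made from diethyl D-tartrate and used in solution.
- The two homotopic vinyl groups are then differentiated: C11–C12 by hydroboration and alkyl–alkyl Suzuki coupling with a C12–C22 bromide made from (R)-propylene oxide (C21 stereocentre) and 8-bromooctan-1-ol; C2=C3 by ozonolysis and Still–Gennari olefination.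
- Ring order: the oxirane is formed first (step 2) and carried through; the 22-membered lactone is closed at O–C1 by macrolactonisation (step 15); desilylation ends the route.

Key step: step 4

Assumption: the sense of induction of the binaphthyl phosphoric acid is taken from simple aldehydes, where the (R)-acid delivers allyl to the Re face, so the (S)-acid is specified for the Si-face additions needed here; if the epoxy aldehyde responds in the opposite sense, the enantiomeric acid takes its place.

**Route**

Step 1
Reactants: 1 diethyl D-tartrate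
Product: 3 diethyl (2R,3R)-2-bromo-3-hydroxybutanedioate, via bromo acetate 2 (not isolated)
Conditions: HBr (33% in AcOH), 0 °C → rt; then EtOH, HBr (cat.), reflux
Reagents that add atoms: hydrogen bromide, Br; acetic acid, CC(=O)O (its acetyl group is in intermediate 2 only)
Why: Acetoxonium-ion formation from the vicinal diol and SN2 opening by bromide (acetoxy-bromination of a tartrate) inverts one carbinol centre, and acid-catalysed transesterification with ethanol then frees the hydroxyl without touching either centre.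

Step 2
Reactants: 3 diethyl (2R,3R)-2-bromo-3-hydroxybutanedioate
Product: 4 diethyl (2S,3S)-oxirane-2,3-dicarboxylate
Conditions: NaOEt, EtOH, 0 °C
Reagents that add atoms: none
Why: Intramolecular Williamson etherification, in which the alkoxide displaces the vicinal bromide with inversion, so that the two inversions together return the trans-(2S,3S)-epoxide with the tartrate configuration at both carbons.

Step 3
Reactants: 4 diethyl (2S,3S)-oxirane-2,3-dicarboxylate
Product: 5 [(2R,3R)-oxirane-2,3-diyl]dimethanol
Conditions: NaBH4, EtOH, 0 °C → rt; non-aqueous work-up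
Reagents that add atoms: none
Why: α-Oxygenated esters are activated enough for borohydride reduction of both ester groups in ethanol, while the epoxide and its two stereocentres are untouched (the descriptors change only through the priority rules).

Step 4
Reactants: 5 [(2R,3R)-oxirane-2,3-diyl]dimethanol; 6 allylboronic acid pinacol ester
Product: 9 (4S,5R,6R,7S)-5,6-epoxydeca-1,9-diene-4,7-diol, via (2S,3S)-oxirane-2,3-dicarbaldehyde 7 (not isolated), via bis(pinacol borate) ester 8 (not isolated)
Conditions: 2-iodoxybenzoic acid (IBX, 3 equiv), EtOAc, 75 °C; filter, 4 Å molecular sieves, add toluene, concentrate partly at 0 °C (never to dryness); then 6 (2.6 equiv), (S)-3,3'-bis(2,4,6-triisopropylphenyl)-1,1'-binaphthyl-2,2'-diyl hydrogen phosphate (10 mol%), toluene, −40 °C; pH 7 buffer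
Reagents that add atoms: none
Why: IBX oxidises both primary alcohols (the trans-epoxide cannot form a lactol, and the insoluble spent oxidant is filtered off), and each formyl group of 7 then reacts with 6 through a closed six-membered chair transition state in which the phosphoric acid hydrogen-bonds to a boronate oxygen while its phosphoryl oxygen holds the formyl hydrogen, forming C4–C5 and C8–C9 (target numbering) with transfer of boron to oxygen. The closest known reactions are the chiral phosphoric acid-catalysed allylboration of aldehydes with pinacol allylboronate, the asymmetric allylboration of α,β-epoxy aldehydes and the two-directional allylation of C2-symmetric tartrate-derived dialdehydes. No ring is closed; the oxirane is a spectator whose two stereocentres come from tartrate and are not epimerised under these non-basic conditions. The two new carbinol centres (4S and 7S) are set by the catalyst, the (S)-acid directing allyl to the Si face of each carbonyl. The selectivity needed is carbonyl facial selectivity against the modest preference expected of the epoxy aldehyde for the erythro adduct; the C2 axis makes the two formyl groups homotopic, so no regiochemistry arises and both additions have the same sense. Because 7 is a single enantiomer, a wrong-face addition gives a diastereomer, which chromatography should remove.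

Step 5
Reactants: 9 (4S,5R,6R,7S)-5,6-epoxydeca-1,9-diene-4,7-diol
Product: 10 (4S,5S,6S,7S)-5,6-epoxy-4,7-bis(triethylsilyloxy)deca-1,9-diene
Conditions: Et3SiCl, imidazole, DMF, 0 °C → rt
Reagents that add atoms: chlorotriethylsilane, CC[Si](Cl)(CC)CC
Why: Imidazole-promoted silylation of both secondary alcohols is mild enough for the epoxide, removes the risk of Payne rearrangement in later basic steps and installs groups that buffered fluoride removes at the end.

Step 6
Reactants: 11 8-bromooctan-1-ol
Product: 12 (8-bromooctyloxy)(tert-butyl)dimethylsilane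
Conditions: t-BuMe2SiCl, imidazole, CH2Cl2, 0 °C → rt
Reagents that add atoms: tert-butylchlorodimethylsilane, CC(C)(C)[Si](C)(C)Cl
Why: Standard silylation of the primary alcohol masks the hydroxyl so that a Grignard reagent can be formed at the bromide.

Step 7
Reactants: 12 (8-bromooctyloxy)(tert-butyl)dimethylsilane; 13 (R)-propylene oxide
Product: 15 (R)-11-[(tert-butyldimethylsilyl)oxy]undecan-2-ol, via Grignard reagent 14 (not isolated)
Conditions: Mg, THF, 40 °C; then 13, CuI (10 mol%), THF, −30 → 0 °C; aq. NH4Cl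
Reagents that add atoms: magnesium, [Mg] (in intermediate 14 only)
Why: Copper-catalysed SN2 opening of the terminal epoxide by the Grignard reagent takes place at the unsubstituted carbon, so the stereocentre of (R)-propylene oxide (C21 of the target) is carried over unchanged.

Step 8
Reactants: 15 (R)-11-[(tert-butyldimethylsilyl)oxy]undecan-2-ol
Product: 16 (R)-11-[(tert-butyldimethylsilyl)oxy]undecan-2-yl acetate
Conditions: Ac2O, pyridine, 4-(dimethylamino)pyridine (cat.), CH2Cl2, rt
Reagents that add atoms: acetic anhydride, CC(=O)OC(C)=O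
Why: Acylation under nucleophilic catalysis gives an ester that should survive the coupling, the ozonolysis and the olefination and that is removed later in the same operation as the methyl ester.

Step 9
Reactants: 16 (R)-11-[(tert-butyldimethylsilyl)oxy]undecan-2-yl acetate
Product: 17 (R)-11-hydroxyundecan-2-yl acetate
Conditions: camphor-10-sulfonic acid (10 mol%), MeOH/CH2Cl2, 0 °C
Reagents that add atoms: none
Why: Acid-catalysed methanolysis cleaves the primary silyl ether quickly at 0 °C, conditions under which the secondary acetate should not transesterify.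

Step 10
Reactants: 17 (R)-11-hydroxyundecan-2-yl acetate
Product: 18 (R)-11-bromoundecan-2-yl acetate
Conditions: CBr4, PPh3, CH2Cl2, 0 °C
Reagents that add atoms: carbon tetrabromide, BrC(Br)(Br)Br
Why: Appel reaction, in which bromide displaces the alkoxyphosphonium ion of the primary alcohol under neutral conditions that leave the remote acetate and stereocentre alone.

Step 11
Reactants: 10 (4S,5S,6S,7S)-5,6-epoxy-4,7-bis(triethylsilyloxy)deca-1,9-diene; 18 (R)-11-bromoundecan-2-yl acetate
Product: 20 (2R,15S,16S,17S,18S)-16,17-epoxy-15,18-bis(triethylsilyloxy)henicos-20-en-2-yl acetate, via B-alkyl-9-BBN 19 (not isolated)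
Conditions: 10 (2.5 equiv), 9-borabicyclo[3.3.1]nonane (9-BBN-H, 1.3 equiv), THF, 0 °C → rt; then 18 (1 equiv), Pd(OAc)2 (4 mol%), PCy3 (8 mol%), K3PO4·H2O (1.2 equiv), THF, rt; unreacted 10 recovered
Reagents that add atoms: 9-borabicyclo[3.3.1]nonane, B1C2CCCC1CCC2 (its atoms are in intermediate 19 only)
Why: Anti-Markovnikov hydroboration of one vinyl group followed by B-alkyl Suzuki–Miyaura coupling with the primary alkyl bromide, where the bulky electron-rich trialkylphosphine makes oxidative addition and coupling outrun β-hydride elimination, joins C11 to C12; the vinyl groups are homotopic, so a deficit of borane and recycling of 10 take care of the differentiation of the two ends.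

Step 12
Reactants: 20 (2R,15S,16S,17S,18S)-16,17-epoxy-15,18-bis(triethylsilyloxy)henicos-20-en-2-yl acetate
Product: 22 (3S,4S,5S,6S,19R)-19-acetoxy-4,5-epoxy-3,6-bis(triethylsilyloxy)icosanal, via secondary ozonide 21 (not isolated)
Conditions: O3, CH2Cl2, −78 °C; then PPh3, −78 °C → rt
Reagents that add atoms: ozone, [O-][O+]=O
Why: Ozonolysis with reductive work-up cleaves the only remaining alkene to the C3 aldehyde, the silyl ethers, epoxide and acetate being inert to ozone at −78 °C.

Step 13
Reactants: 22 (3S,4S,5S,6S,19R)-19-acetoxy-4,5-epoxy-3,6-bis(triethylsilyloxy)icosanal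
Product: 23 methyl (2Z,5S,6S,7S,8S,21R)-21-acetoxy-6,7-epoxy-5,8-bis(triethylsilyloxy)docos-2-enoate
Conditions: (CF3CH2O)2P(O)CH2CO2Me, KN(SiMe3)2, 18-crown-6, THF, −78 °C
Reagents that add atoms: methyl bis(2,2,2-trifluoroethyl)phosphonoacetate, COC(=O)CP(=O)(OCC(F)(F)F)OCC(F)(F)F
Why: Still–Gennari olefination, in which the electron-poor phosphonate under dissociating conditions eliminates rapidly from the kinetic adduct and so should give the (Z)-enoate, at a temperature at which the β-silyloxy aldehyde does not eliminate.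

Step 14
Reactants: 23 methyl (2Z,5S,6S,7S,8S,21R)-21-acetoxy-6,7-epoxy-5,8-bis(triethylsilyloxy)docos-2-enoate
Product: 24 (2Z,5S,6S,7S,8S,21R)-6,7-epoxy-21-hydroxy-5,8-bis(triethylsilyloxy)docos-2-enoic acid
Conditions: LiOH·H2O, THF/MeOH/H2O, 0 °C → rt; then 0.5 M HCl to pH 4, 0 °C
Reagents that add atoms: lithium hydroxide, [Li+].[OH-]
Why: Saponification cleaves the methyl ester and the C21 acetate in one operation by acyl–oxygen fission, so the C21 configuration is retained, and the cold, brief acidification should spare the triethylsilyl ethers.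

Step 15
Reactants: 24 (2Z,5S,6S,7S,8S,21R)-6,7-epoxy-21-hydroxy-5,8-bis(triethylsilyloxy)docos-2-enoic acid
Product: 26 (2Z,5S,6S,7S,8S,21R)-6,7-epoxy-5,8-bis(triethylsilyloxy)docos-2-en-21-olide, via mixed anhydride 25 (not isolated)
Conditions: 2,4,6-Cl3C6H2COCl, Et3N, THF, rt; then slow addition to 4-(dimethylamino)pyridine, toluene, rt, high dilution
Reagents that add atoms: 2,4,6-trichlorobenzoyl chloride, O=C(Cl)c1c(Cl)cc(Cl)cc1Cl (its acyl group is in intermediate 25 only)
Why: Yamaguchi macrolactonisation, in which the mixed anhydride acylates the pyridine catalyst and the C21 hydroxyl, the only free hydroxyl, closes the 22-membered ring under high dilution with retention at C21 because its C–O bond is not broken.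

Step 16
Reactants: 26 (2Z,5S,6S,7S,8S,21R)-6,7-epoxy-5,8-bis(triethylsilyloxy)docos-2-en-21-olide
Product: 27 CIML C, (2Z,5S,6R,7R,8S,21R)-6,7-epoxy-5,8-dihydroxydocos-2-en-21-olide
Conditions: HF·pyridine, pyridine, THF, 0 °C
Reagents that add atoms: none
Why: Pyridine-buffered HF·pyridine cleaves the two triethylsilyl ethers at 0 °C under conditions that should be too mild to open the epoxide, to start a Payne rearrangement or to move the lactone onto the C5 hydroxyl.

**Compound list**
1 | diethyl D-tartrate, diethyl (2S,3S)-2,3-dihydroxybutanedioate | CCOC(=O)[C@@H](O)[C@H](O)C(=O)OCC | starting material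
2 | diethyl (2R,3R)-2-acetoxy-3-bromobutanedioate | CCOC(=O)[C@@H](OC(C)=O)[C@@H](Br)C(=O)OCC | intermediate (not isolated)
3 | diethyl (2R,3R)-2-bromo-3-hydroxybutanedioate | CCOC(=O)[C@@H](O)[C@@H](Br)C(=O)OCC | intermediate
4 | diethyl (2S,3S)-oxirane-2,3-dicarboxylate | CCOC(=O)[C@H]1O[C@@H]1C(=O)OCC | intermediate
5 | [(2R,3R)-oxirane-2,3-diyl]dimethanol | OC[C@H]1O[C@@H]1CO | intermediate
6 | allylboronic acid pinacol ester | C=CCB1OC(C)(C)C(C)(C)O1 | starting material
7 | (2S,3S)-oxirane-2,3-dicarbaldehyde | O=C[C@H]1O[C@@H]1C=O | intermediate (not isolated)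
8 | (4S,5R,6R,7S)-5,6-epoxy-4,7-bis[(4,4,5,5-tetramethyl-1,3,2-dioxaborolan-2-yl)oxy]deca-1,9-diene | C=CC[C@H](OB2OC(C)(C)C(C)(C)O2)[C@H]1O[C@@H]1[C@@H](OB3OC(C)(C)C(C)(C)O3)CC=C | intermediate (not isolated)
9 | (4S,5R,6R,7S)-5,6-epoxydeca-1,9-diene-4,7-diol | C=CC[C@H](O)[C@H]1O[C@@H]1[C@@H](O)CC=C | intermediate
10 | (4S,5S,6S,7S)-5,6-epoxy-4,7-bis(triethylsilyloxy)deca-1,9-diene (same spatial arrangement as 9) | C=CC[C@H](O[Si](CC)(CC)CC)[C@H]1O[C@@H]1[C@@H](O[Si](CC)(CC)CC)CC=C | intermediate
11 | 8-bromooctan-1-ol | OCCCCCCCCBr | starting material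
12 | (8-bromooctyloxy)(tert-butyl)dimethylsilane | CC(C)(C)[Si](C)(C)OCCCCCCCCBr | intermediate
13 | (R)-propylene oxide | C[C@@H]1CO1 | starting material
14 | {8-[(tert-butyldimethylsilyl)oxy]octyl}magnesium bromide | CC(C)(C)[Si](C)(C)OCCCCCCCC[Mg]Br | intermediate (not isolated)
15 | (R)-11-[(tert-butyldimethylsilyl)oxy]undecan-2-ol | C[C@@H](O)CCCCCCCCCO[Si](C)(C)C(C)(C)C | intermediate
16 | (R)-11-[(tert-butyldimethylsilyl)oxy]undecan-2-yl acetate | C[C@@H](OC(C)=O)CCCCCCCCCO[Si](C)(C)C(C)(C)C | intermediate
17 | (R)-11-hydroxyundecan-2-yl acetate | C[C@@H](OC(C)=O)CCCCCCCCCO | intermediate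
18 | (R)-11-bromoundecan-2-yl acetate | C[C@@H](OC(C)=O)CCCCCCCCCBr | intermediate
19 | 9-[(4S,5S,6S,7S)-5,6-epoxy-4,7-bis(triethylsilyloxy)dec-9-en-1-yl]-9-borabicyclo[3.3.1]nonane | C=CC[C@H](O[Si](CC)(CC)CC)[C@H]1O[C@@H]1[C@@H](O[Si](CC)(CC)CC)CCCB2C3CCCC2CCC3 | intermediate (not isolated)
20 | (2R,15S,16S,17S,18S)-16,17-epoxy-15,18-bis(triethylsilyloxy)henicos-20-en-2-yl acetate | C[C@@H](OC(C)=O)CCCCCCCCCCCC[C@H](O[Si](CC)(CC)CC)[C@H]1O[C@@H]1[C@@H](O[Si](CC)(CC)CC)CC=C | intermediate
21 | secondary ozonide of 20 (1,2,4-trioxolane in place of the vinyl group, both epimers at the trioxolane carbon) | C[C@@H](OC(C)=O)CCCCCCCCCCCC[C@H](O[Si](CC)(CC)CC)[C@H]1O[C@@H]1[C@@H](O[Si](CC)(CC)CC)CC2OCOO2 | intermediate (not isolated)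
22 | (3S,4S,5S,6S,19R)-19-acetoxy-4,5-epoxy-3,6-bis(triethylsilyloxy)icosanal | C[C@@H](OC(C)=O)CCCCCCCCCCCC[C@H](O[Si](CC)(CC)CC)[C@H]1O[C@@H]1[C@@H](O[Si](CC)(CC)CC)CC=O | intermediate
23 | methyl (2Z,5S,6S,7S,8S,21R)-21-acetoxy-6,7-epoxy-5,8-bis(triethylsilyloxy)docos-2-enoate | C[C@@H](OC(C)=O)CCCCCCCCCCCC[C@H](O[Si](CC)(CC)CC)[C@H]1O[C@@H]1[C@@H](O[Si](CC)(CC)CC)C/C=C\C(=O)OC | intermediate
24 | (2Z,5S,6S,7S,8S,21R)-6,7-epoxy-21-hydroxy-5,8-bis(triethylsilyloxy)docos-2-enoic acid | C[C@@H](O)CCCCCCCCCCCC[C@H](O[Si](CC)(CC)CC)[C@H]1O[C@@H]1[C@@H](O[Si](CC)(CC)CC)C/C=C\C(=O)O | intermediate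
25 | mixed anhydride of 24 and 2,4,6-trichlorobenzoic acid | C[C@@H](O)CCCCCCCCCCCC[C@H](O[Si](CC)(CC)CC)[C@H]1O[C@@H]1[C@@H](O[Si](CC)(CC)CC)C/C=C\C(=O)OC(=O)c2c(Cl)cc(Cl)cc2Cl | intermediate (not isolated)
26 | (2Z,5S,6S,7S,8S,21R)-6,7-epoxy-5,8-bis(triethylsilyloxy)docos-2-en-21-olide (5,8-bis-O-triethylsilyl ether of the target) | C[C@@H]1CCCCCCCCCCCC[C@H](O[Si](CC)(CC)CC)[C@H]2O[C@@H]2[C@@H](O[Si](CC)(CC)CC)C/C=C\C(=O)O1 | intermediate
27 | CIML C, (2Z,5S,6R,7R,8S,21R)-6,7-epoxy-5,8-dihydroxydocos-2-en-21-olide | C[C@@H]1CCCCCCCCCCCC[C@H](O)[C@H]2O[C@@H]2[C@@H](O)C/C=C\C(=O)O1 | target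

**Step count**
Total: 16 steps. Longest linear sequence: 11 steps (steps 1–5 and 11–16 from diethyl D-tartrate; the side-chain branch, steps 6–10 and 11–16, is equally long).

**Steps most likely to fail**

Step 4. The catalyst may fail to override the facial preference of the epoxy aldehyde in the mismatched sense, and residues of the oxidation or hydration of the dialdehyde may slow the acid catalyst, so that wrong-face addition at one or both ends erodes the yield of the threo,threo-diol. The fallback works with the substrate's preference and corrects the configuration afterwards. It sets out from dialdehyde 7, generated as before, and uses the enantiomeric (R)-phosphoric acid with 6, which should give, through the bis(pinacol borate) ester of the erythro,erythro adduct F1, the (4R,5R,6R,7R)-5,6-epoxydeca-1,9-diene-4,7-diol F2. A double Mitsunobu reaction (4-nitrobenzoic acid, PPh3, diisopropyl azodicarboxylate, toluene, 0 °C) inverts both carbinols to give (4S,5R,6R,7S)-5,6-epoxydeca-1,9-diene-4,7-diyl bis(4-nitrobenzoate) F3. Methanolysis (K2CO3, MeOH, 0 °C, short contact to avoid Payne rearrangement) comes back to the route at diol 9.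

Step 11. Hydroboration of a diene with homotopic ends is statistical, and the mixture of mono- and bis-borane enters the coupling unpurified; slow transmetalation, protodeboronation or β-hydride elimination at the alkylpalladium stage would then consume the bromide without coupling. The fallback separates the differentiation of the ends from the C–C bond formation and reverses the polarity of the partners. It sets out from 10: the same sub-stoichiometric hydroboration is followed by oxidation (NaBO3·4H2O, THF/H2O) and chromatography, with recovery of 10, to give (4S,5S,6S,7S)-5,6-epoxy-4,7-bis(triethylsilyloxy)dec-9-en-1-ol F4. Iodination (I2, PPh3, imidazole, CH2Cl2, 0 °C) gives (4S,5S,6S,7S)-5,6-epoxy-10-iodo-4,7-bis(triethylsilyloxy)dec-1-ene F5. Bromide 18 is converted by zinc insertion (Zn dust, LiCl, THF, 50 °C) into [(R)-10-acetoxyundecyl]zinc bromide F6. Negishi alkyl–alkyl coupling of F5 with F6 ([PdCl2(IPr)(3-chloropyridine)], IPr = 1,3-bis(2,6-diisopropylphenyl)imidazol-2-ylidene, THF/N-methylpyrrolidone, rt) comes back to the route at 20.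

Step 15. Activation of the (Z)-enoic acid in the presence of the nucleophilic pyridine may isomerise the alkene to E through reversible conjugate addition, and intermolecular esterification may compete with ring closure. The fallback forms the ester bond first, intermolecularly, and closes the ring by the olefination itself. It sets out from 20: methanolysis of the acetate (K2CO3, MeOH, 0 °C → rt) gives (2R,15S,16S,17S,18S)-16,17-epoxy-15,18-bis(triethylsilyloxy)henicos-20-en-2-ol F7. Esterification with 2-[bis(2,2,2-trifluoroethoxy)phosphoryl]acetic acid (N,N'-dicyclohexylcarbodiimide, 4-(dimethylamino)pyridine (cat.), CH2Cl2) gives the phosphonoacetate ester of F7, F8. Ozonolysis (O3, CH2Cl2, −78 °C; PPh3) passes through the secondary ozonide of F8, F9, to the aldehyde phosphonoacetate F10. Intramolecular Still–Gennari olefination (K2CO3, 18-crown-6, toluene, high dilution, 0 °C → rt) closes the 22-membered ring directly as the (Z)-enoate and comes back to the route at 26, so that 22–25 are not needed.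

**Further compounds**
F1 | step 4 | (4R,5R,6R,7R)-5,6-epoxy-4,7-bis[(4,4,5,5-tetramethyl-1,3,2-dioxaborolan-2-yl)oxy]deca-1,9-diene | C=CC[C@@H](OB2OC(C)(C)C(C)(C)O2)[C@H]1O[C@@H]1[C@H](OB3OC(C)(C)C(C)(C)O3)CC=C
F2 | step 4 | (4R,5R,6R,7R)-5,6-epoxydeca-1,9-diene-4,7-diol | C=CC[C@@H](O)[C@H]1O[C@@H]1[C@H](O)CC=C
F3 | step 4 | (4S,5R,6R,7S)-5,6-epoxydeca-1,9-diene-4,7-diyl bis(4-nitrobenzoate) | C=CC[C@H](OC(=O)c2ccc(cc2)[N+](=O)[O-])[C@H]1O[C@@H]1[C@@H](OC(=O)c3ccc(cc3)[N+](=O)[O-])CC=C
F4 | step 11 | (4S,5S,6S,7S)-5,6-epoxy-4,7-bis(triethylsilyloxy)dec-9-en-1-ol | C=CC[C@H](O[Si](CC)(CC)CC)[C@H]1O[C@@H]1[C@@H](O[Si](CC)(CC)CC)CCCO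
F5 | step 11 | (4S,5S,6S,7S)-5,6-epoxy-10-iodo-4,7-bis(triethylsilyloxy)dec-1-ene | C=CC[C@H](O[Si](CC)(CC)CC)[C@H]1O[C@@H]1[C@@H](O[Si](CC)(CC)CC)CCCI
F6 | step 11 | [(R)-10-acetoxyundecyl]zinc bromide | C[C@@H](OC(C)=O)CCCCCCCCC[Zn]Br
F7 | step 15 | (2R,15S,16S,17S,18S)-16,17-epoxy-15,18-bis(triethylsilyloxy)henicos-20-en-2-ol | C[C@@H](O)CCCCCCCCCCCC[C@H](O[Si](CC)(CC)CC)[C@H]1O[C@@H]1[C@@H](O[Si](CC)(CC)CC)CC=C
F8 | step 15 | (2R,15S,16S,17S,18S)-16,17-epoxy-15,18-bis(triethylsilyloxy)henicos-20-en-2-yl 2-[bis(2,2,2-trifluoroethoxy)phosphoryl]acetate | C[C@@H](OC(=O)CP(=O)(OCC(F)(F)F)OCC(F)(F)F)CCCCCCCCCCCC[C@H](O[Si](CC)(CC)CC)[C@H]1O[C@@H]1[C@@H](O[Si](CC)(CC)CC)CC=C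
F9 | step 15 | secondary ozonide of F8 (1,2,4-trioxolane in place of the vinyl group, both epimers at the trioxolane carbon) | C[C@@H](OC(=O)CP(=O)(OCC(F)(F)F)OCC(F)(F)F)CCCCCCCCCCCC[C@H](O[Si](CC)(CC)CC)[C@H]1O[C@@H]1[C@@H](O[Si](CC)(CC)CC)CC2OCOO2
F10 | step 15 | (2R,15S,16S,17S,18S)-16,17-epoxy-20-oxo-15,18-bis(triethylsilyloxy)icosan-2-yl 2-[bis(2,2,2-trifluoroethoxy)phosphoryl]acetate | C[C@@H](OC(=O)CP(=O)(OCC(F)(F)F)OCC(F)(F)F)CCCCCCCCCCCC[C@H](O[Si](CC)(CC)CC)[C@H]1O[C@@H]1[C@@H](O[Si](CC)(CC)CC)CC=O
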